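The benzene ring (C1 benzylic; Br on C2, C3, C6; OH on C4, C5) is disconnected at C3, the C–Br carbon flanked by C2 and oxygen-bearing C4. Deleting C3 leaves a cyclopentane-1,2-dione ring that is mirror-symmetric through C1 and therefore derives from a symmetric cyclopentene. In one operation dibromocarbene adds across the C2=C4 silyl enol ether of the dione monoketal and the strained dibromocyclopropane opens. This forges C2–C3 and C3–C4, enlarges the five-membered carbocycle to the six-membered one, and delivers the C3 bromine at catechol oxidation level. The precursor 9 is the tert-butyldimethylsilyl enol ether of the monoketal, sturdier towards tert-butoxide than a trimethylsilyl ether.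

Key step: step 7

Remark: every chiral intermediate is racemic and the diastereomer mixtures 6, 7 and 11 are carried on unseparated, because all sp3 ring stereocentres are lost on aromatisation; ring carbons of all intermediates carry the arene numbers C1–C6.

Step 1
Reactants: 1 cyclopent-3-en-1-ylmethanol
Product: 2 cyclopent-3-en-1-ylmethyl methanesulfonate
Conditions: MsCl, Et3N, CH2Cl2, 0 °C
Reagents that add atoms: methanesulfonyl chloride, CS(=O)(=O)Cl
Why: Mesylation of an unhindered primary alcohol turns OH into a leaving group and leaves the isolated alkene untouched.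

Step 2
Reactants: 2 cyclopent-3-en-1-ylmethyl methanesulfonate; 3 pyrrolidin-2-one
Product: 5 1-(cyclopent-3-en-1-ylmethyl)pyrrolidin-2-one, via sodium lactamate 4 (not isolated)
Conditions: NaH, DMF, 0 °C; then 2, 60 °C
Reagents that add atoms: none
Why: SN2 N-alkylation of a sodium lactamate by a primary mesylate in a dipolar aprotic solvent is routine, favours nitrogen over oxygen, and gives an achiral (mirror-symmetric) product.

Step 3
Reactants: 5 1-(cyclopent-3-en-1-ylmethyl)pyrrolidin-2-one
Product: 6 1-[(3-hydroxy-4-oxocyclopentyl)methyl]pyrrolidin-2-one (racemic, cis/trans mixture)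
Conditions: RuCl3 (1 mol%), KHSO5 (as 2KHSO5·KHSO4·K2SO4), NaHCO3, EtOAc–MeCN–H2O, rt, short contact time
Reagents that add atoms: potassium peroxymonosulfate, [K+].[O-]S(=O)(=O)OO
Why: RuO4-catalysed ketohydroxylation: RuO4 formed in situ adds (3+2) to the only alkene and peroxymonosulfate oxidises the ruthenate ester to the acyloin within minutes, much faster than RuO4 attacks the lactam N–CH2 groups; the two alkene carbons are enantiotopic, so one constitution results, and the uncontrolled carbinol centre is removed in step 5.

Step 4
Reactants: 6 1-[(3-hydroxy-4-oxocyclopentyl)methyl]pyrrolidin-2-one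
Product: 7 1-[(6-hydroxy-1,4-dioxaspiro[4.4]nonan-8-yl)methyl]pyrrolidin-2-one (racemic, diastereomer mixture)
Conditions: HOCH2CH2OH, TsOH·H2O (cat.), toluene, Dean–Stark, reflux
Reagents that add atoms: ethylene glycol, OCCO
Why: Acid-catalysed ketalisation driven by azeotropic water removal, as practised on 2-hydroxycycloalkanones; acyloin tautomerism is harmless because exchanging C=O and CHOH regenerates the same constitution, and the lactam is inert.

Step 5
Reactants: 7 1-[(6-hydroxy-1,4-dioxaspiro[4.4]nonan-8-yl)methyl]pyrrolidin-2-one
Product: 8 1-[(6-oxo-1,4-dioxaspiro[4.4]nonan-8-yl)methyl]pyrrolidin-2-one (racemic)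
Conditions: n-Pr4N[RuO4] (5 mol%), NMO, 4 Å MS, CH2Cl2, rt
Reagents that add atoms: none
Why: Ley–Griffith oxidation of a secondary alcohol under neutral, anhydrous conditions spares ketal and lactam and merges the diastereomers into one ketone whose only enolisable position is C2.

Step 6
Reactants: 8 1-[(6-oxo-1,4-dioxaspiro[4.4]nonan-8-yl)methyl]pyrrolidin-2-one
Product: 9 1-{[6-(tert-butyldimethylsilyloxy)-1,4-dioxaspiro[4.4]non-6-en-8-yl]methyl}pyrrolidin-2-one (racemic)
Conditions: TBSOTf (1.1 equiv), Et3N (excess), CH2Cl2, −78 to 0 °C
Reagents that add atoms: tert-butyldimethylsilyl triflate, CC(C)(C)[Si](C)(C)OS(=O)(=O)C(F)(F)F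
Why: Soft enolisation and O-silylation, well known for α,α-dialkoxy ketones, can only run towards C2 because C5 is quaternary; limiting the triflate under excess amine avoids ketal opening and lactam silylation, and the product tolerates aqueous work-up.

Step 7
Reactants: 9 1-{[6-(tert-butyldimethylsilyloxy)-1,4-dioxaspiro[4.4]non-6-en-8-yl]methyl}pyrrolidin-2-one; 10 bromoform
Product: 12 1-[(7-bromo-6-oxo-1,4-dioxaspiro[4.5]dec-7-en-9-yl)methyl]pyrrolidin-2-one (racemic), via dibromocyclopropane 11 (not isolated)
Conditions: CHBr3, KOt-Bu (added last, in portions), toluene–pentane, −30 °C to rt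
Reagents that add atoms: bromoform (10), BrC(Br)Br
Why: Bromoform is deprotonated by KOt-Bu and loses bromide (α-elimination) to give singlet dibromocarbene, which adds in a concerted (2+1) cheletropic step to the C2=C4 enol ether, forming C2–C3 and C3–C4 and closing the three-membered ring of 11. The strained 6,6-dibromobicyclo[3.1.0]hexane then undergoes disrotatory two-electron electrocyclic cleavage of the shared C2–C4 bond as the endo bromide departs (Woodward–Hoffmann–DePuy mode), so the six-membered ring is closed by ring enlargement rather than by end-to-end cyclisation, and the silyloxy-stabilised allyl cation gives up silicon to bromide or tert-butoxide and collapses to the 2-bromoenone. The closest known reaction type is the dihalocarbene homologation of cyclic silyl enol ethers to 2-halocycloalk-2-enones, which also converts indanone enol ethers into 2-halo-1-naphthols; only the neighbouring ketal is an untried spectator. Site selectivity is secured twice: the enol ether is the only electron-rich π bond (lactam carbonyl and ketal do not react with the electrophilic carbene), and the quaternary ketal carbon C5 allowed enolisation only towards C2, so the new carbon can enter only between C2 and C4, while a second addition is excluded because the product alkene is electron-poor. No stereocentre is created in 12, since attack on either face of 9 gives an adduct that owns an endo bromide, both cyclopropane centres vanish on opening, and the untouched racemic C1 centre is erased in step 8. The tert-butyldimethylsilyl group slows the Si–O cleavage by tert-butoxide that would divert a trimethylsilyl ether to the potassium enolate, and cold portionwise addition of the base keeps 12 away from excess base and tribromomethanide.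

Step 8
Reactants: 12 1-[(7-bromo-6-oxo-1,4-dioxaspiro[4.5]dec-7-en-9-yl)methyl]pyrrolidin-2-one
Product: 14 1-[(3-bromo-4,5-dihydroxyphenyl)methyl]pyrrolidin-2-one, via aryl 2-hydroxyethyl ether 13 (not isolated)
Conditions: BBr3 (4 equiv), CH2Cl2, −78 °C to rt; then H2O
Reagents that add atoms: none
Why: Lewis-acid ketal opening, aromatisation and BBr3 aryl alkyl ether cleavage in one flask: boron opens the dioxolane, the oxocarbenium ion loses the C6 proton while the enone enolises, so the ring aromatises to the boron-bound ether 13 (an isomer of 12 that aqueous acid could not hydrolyse further), and bromide then attacks the O–CH2 carbon to free the catechol, a dealkylation that N-benzyl lactams are known to survive.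

Step 9
Reactants: 14 1-[(3-bromo-4,5-dihydroxyphenyl)methyl]pyrrolidin-2-one
Product: 16 1-[(2,3,6-tribromo-4,5-dihydroxyphenyl)methyl]pyrrolidin-2-one, via 2,3-dibromocatechol 15 (not isolated)
Conditions: Br2 (2.0–2.1 equiv), AcOH, rt
Reagents that add atoms: bromine, BrBr
Why: Electrophilic aromatic bromination: the C5 hydroxyl activates its para (C2) and ortho (C6) positions, the only free ring carbons, so two equivalents of Br2 fill them in turn as in the exhaustive bromination of 4-alkylcatechols, and exact stoichiometry guards against ipso attack at C1 and oxidation to the o-quinone.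

Compound list
1 | cyclopent-3-en-1-ylmethanol | OCC1CC=CC1 | starting material
2 | cyclopent-3-en-1-ylmethyl methanesulfonate | CS(=O)(=O)OCC1CC=CC1 | intermediate
3 | pyrrolidin-2-one | O=C1CCCN1 | starting material
4 | sodium 2-oxopyrrolidin-1-ide (not isolated) | O=C1CCC[N-]1.[Na+] | intermediate
5 | 1-(cyclopent-3-en-1-ylmethyl)pyrrolidin-2-one (achiral) | O=C1CCCN1CC1CC=CC1 | intermediate
6 | 1-[(3-hydroxy-4-oxocyclopentyl)methyl]pyrrolidin-2-one (racemic, cis/trans mixture) | O=C1CCCN1CC1CC(O)C(=O)C1 | intermediate
7 | 1-[(6-hydroxy-1,4-dioxaspiro[4.4]nonan-8-yl)methyl]pyrrolidin-2-one (racemic, diastereomer mixture) | O=C1CCCN1CC1CC(O)C2(C1)OCCO2 | intermediate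
8 | 1-[(6-oxo-1,4-dioxaspiro[4.4]nonan-8-yl)methyl]pyrrolidin-2-one (racemic) | O=C1CCCN1CC1CC(=O)C2(C1)OCCO2 | intermediate
9 | 1-{[6-(tert-butyldimethylsilyloxy)-1,4-dioxaspiro[4.4]non-6-en-8-yl]methyl}pyrrolidin-2-one (racemic) | O=C1CCCN1CC1C=C(O[Si](C)(C)C(C)(C)C)C2(C1)OCCO2 | intermediate
10 | bromoform | BrC(Br)Br | starting material
11 | 1-{[6,6-dibromo-1-(tert-butyldimethylsilyloxy)spiro[bicyclo[3.1.0]hexane-2,2'-[1,3]dioxolan]-4-yl]methyl}pyrrolidin-2-one (racemic, diastereomer mixture, not isolated) | O=C1CCCN1CC1CC2(OCCO2)C3(O[Si](C)(C)C(C)(C)C)C1C3(Br)Br | intermediate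
12 | 1-[(7-bromo-6-oxo-1,4-dioxaspiro[4.5]dec-7-en-9-yl)methyl]pyrrolidin-2-one (racemic) | O=C1CCCN1CC1C=C(Br)C(=O)C2(C1)OCCO2 | intermediate
13 | 1-{[3-bromo-4-hydroxy-5-(2-hydroxyethoxy)phenyl]methyl}pyrrolidin-2-one (boron-bound in the flask, not isolated) | O=C1CCCN1Cc1cc(Br)c(O)c(OCCO)c1 | intermediate
14 | 1-[(3-bromo-4,5-dihydroxyphenyl)methyl]pyrrolidin-2-one | O=C1CCCN1Cc1cc(Br)c(O)c(O)c1 | intermediate
15 | 1-[(2,3-dibromo-4,5-dihydroxyphenyl)methyl]pyrrolidin-2-one (not isolated) | O=C1CCCN1Cc1cc(O)c(O)c(Br)c1Br | intermediate
16 | 1-[(2,3,6-tribromo-4,5-dihydroxyphenyl)methyl]pyrrolidin-2-one | O=C1CCCN1Cc1c(Br)c(O)c(O)c(Br)c1Br | target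

Total step count: 9. Longest linear sequence: 9 steps (from 1).

Steps most likely to fail

Step 7. Three processes threaten it:
- Si–O cleavage by tert-butoxide ahead of cyclopropanation.
- Sluggish carbene capture beside the spiroketal.
- Attack of base or tribromomethanide on the freshly formed bromoenone.

The fallback sets out from 9 and returns at 12. It performs the same C3 insertion with a methylene carbenoid and adds the bromine afterwards. Et2Zn and CH2I2 (Furukawa variant of the Simmons–Smith reaction) should convert 9 into the silyloxycyclopropane F1. FeCl3 in DMF cleaves the shared C2–C4 bond by one-electron oxidation (Saegusa ring enlargement) to the ring-enlarged β-chloro ketone F2. NaOAc in MeOH eliminates HCl to give the enone ketal F3. Br2 in CH2Cl2 adds across C2=C3 to give the dibromo ketone F4, and Et3N removes HBr from it to give 12.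

Step 8. The sensitive bromoenone may break down, or the benzylic C–N bond may be cut, under the strong Lewis acid before aromatisation is complete; ether cleavage may also stall. The fallback sets out from 12 and returns at 16, and it separates the three events. Catalytic TsOH in dry toluene isomerises 12 to 13, which is now isolated. Br2 (two equivalents, CH2Cl2) fills C2 and C6 under the direction of the C5 alkoxy group, by way of the 2,3-dibromo ether F5, to give the tribromo ether F6. BBr3 is applied only at the end, to a robust and fully substituted arene, and gives 16.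

Step 3. The acyloin may be over-oxidised with C–C cleavage, or RuO4 may oxidise the lactam N–CH2 groups in competition. The fallback sets out from 5 and returns at 6. Upjohn dihydroxylation (OsO4 cat., NMO, acetone–H2O) gives the cis-diol F7. Selective mono-oxidation of this vicinal diol with NaBrO3/NaHSO3 in MeCN–H2O gives 6.

Further compounds
F1 | step 7 | 1-{[1-(tert-butyldimethylsilyloxy)spiro[bicyclo[3.1.0]hexane-2,2'-[1,3]dioxolan]-4-yl]methyl}pyrrolidin-2-one (racemic, diastereomer mixture) | O=C1CCCN1CC1CC2(OCCO2)C3(O[Si](C)(C)C(C)(C)C)C1C3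
F2 | step 7 | 1-[(8-chloro-6-oxo-1,4-dioxaspiro[4.5]decan-9-yl)methyl]pyrrolidin-2-one (racemic, diastereomer mixture) | O=C1CCCN1CC1CC2(OCCO2)C(=O)CC1Cl
F3 | step 7 | 1-[(6-oxo-1,4-dioxaspiro[4.5]dec-7-en-9-yl)methyl]pyrrolidin-2-one (racemic) | O=C1CCCN1CC1C=CC(=O)C2(C1)OCCO2
F4 | step 7 | 1-[(7,8-dibromo-6-oxo-1,4-dioxaspiro[4.5]decan-9-yl)methyl]pyrrolidin-2-one (racemic, diastereomer mixture) | O=C1CCCN1CC1CC2(OCCO2)C(=O)C(Br)C1Br
F5 | step 8 | 1-{[2,3-dibromo-4-hydroxy-5-(2-hydroxyethoxy)phenyl]methyl}pyrrolidin-2-one | O=C1CCCN1Cc1cc(OCCO)c(O)c(Br)c1Br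
F6 | step 8 | 1-{[2,3,6-tribromo-4-hydroxy-5-(2-hydroxyethoxy)phenyl]methyl}pyrrolidin-2-one | O=C1CCCN1Cc1c(Br)c(OCCO)c(O)c(Br)c1Br
F7 | step 3 | 1-{[cis-3,4-dihydroxycyclopentyl]methyl}pyrrolidin-2-one (both meso diastereomers) | O=C1CCCN1CC1C[C@@H](O)[C@@H](O)C1
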